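**Retrosynthetic overview**
1. Target 15 ⇒ triketone 13: the spiro C5'–C6' bond and the C7'–OOH bond are made together in the last step by an oxidative radical 6-endo spirocyclisation with O2 capture.
2. 13 ⇒ ketone 12 (MeMgBr addition) ⇒ triketone 6 + α-methylene ketone 11 (Michael addition; 11 is released from Mannich base 10).
3. 10 ⇒ cyclopent-2-en-1-one + isopropenylmagnesium bromide + iminium salt (asymmetric conjugate addition with Mannich trapping; sets the absolute configuration).
4. 6 ⇒ triacylmethane 5 (Claisen ring closure) ⇒ methyl acetoacetate + 2 prenyl bromide + 2 acetyl chloride.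
5. Ring order: triketone ring (step 3), cyclopentane (bought in as cyclopentenone), spiro cyclohexane (step 7).

Assumption: 6, 12 and 13 are drawn as dienol tautomers and 15 as the tautomer of the given SMILES; the ligand antipode written in step 4 is taken to give the 3R adduct (its mirror image is used if the sense is opposite).

**Route**

Step 1
Reactants: 1 methyl acetoacetate; 2 prenyl bromide (1-bromo-3-methylbut-2-ene, 2.3 equiv)
Product: 3 methyl 2-acetyl-5-methyl-2-(3-methylbut-2-en-1-yl)hex-4-enoate
Conditions: K2CO3 (3 equiv), DMF, 50 °C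
Reagents that add atoms: none
Why: Double C-alkylation of the β-keto ester (acetoacetic ester alkylation) with a soft allylic bromide builds the quaternary gem-diprenyl carbon; no stereocentre is formed.

Step 2
Reactants: 3 methyl 2-acetyl-5-methyl-2-(3-methylbut-2-en-1-yl)hex-4-enoate; 4 acetyl chloride (2.3 equiv)
Product: 5 methyl 4-acetyl-2,2-bis(3-methylbut-2-en-1-yl)-3,5-dioxohexanoate
Conditions: MgBr2·OEt2 (2.5 equiv), i-Pr2NEt (4.5 equiv), CH2Cl2, 0 → 23 °C
Reagents that add atoms: none
Why: Soft-enolisation C-acylation (Rathke/Coltart type, magnesium chelate) at the only enolisable position, the acetyl CH3, runs twice because the first-formed magnesium β-diketonate is itself C-acylated, giving the triacylmethane; no stereocentre.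

Step 3
Reactants: 5 methyl 4-acetyl-2,2-bis(3-methylbut-2-en-1-yl)-3,5-dioxohexanoate
Product: 6 2-acetyl-3,5-dihydroxy-4,4-bis(3-methylbut-2-en-1-yl)cyclohexa-2,5-dien-1-one
Conditions: LiN(i-Pr)2 (2.4 equiv), THF, −78 → 0 °C; then 1 M HCl
Reagents that add atoms: none
Why: Intramolecular Claisen (Dieckmann-type) condensation: the dianion (triacylmethanide plus terminal acetyl carbanion) attacks the non-enolisable ester in a 6-exo-trig closure and the product is held as its stabilised dienolate, so the triketone ring arrives with the acetyl group already in place; no stereocentre.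

Step 4
Reactants: 7 cyclopent-2-en-1-one; 8 isopropenylmagnesium bromide (1.2 equiv)
Product: 10 (2R,3R)-2-[(dimethylamino)methyl]-3-(prop-1-en-2-yl)cyclopentan-1-one, via magnesium enolate 9 (not isolated)
Conditions: CuBr·SMe2 (5 mol %), (R)-1-[(S)-2-(diphenylphosphino)ferrocenyl]ethyldicyclohexylphosphine (6 mol %), t-BuOMe, −75 °C; then the iminium iodide, THF, −75 → 0 °C
Reagents that add atoms: N,N-dimethylmethyleneiminium iodide (Eschenmoser's salt), C=[N+](C)C.[I-]
Why: Copper-catalysed asymmetric conjugate addition of the Grignard reagent (Feringa type) sets C-3 (R) under ligand control, and the regiodefined magnesium enolate is trapped by the iminium salt (Mannich reaction) anti to the isopropenyl group, which fixes the carbon that later carries the CH2 link to the triketone.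

Step 5
Reactants: 10 (2R,3R)-2-[(dimethylamino)methyl]-3-(prop-1-en-2-yl)cyclopentan-1-one (1.1 equiv); 6 2-acetyl-3,5-dihydroxy-4,4-bis(3-methylbut-2-en-1-yl)cyclohexa-2,5-dien-1-one
Product: 12 2-acetyl-3,5-dihydroxy-4,4-bis(3-methylbut-2-en-1-yl)-6-{[(1S,5R)-2-oxo-5-(prop-1-en-2-yl)cyclopentyl]methyl}cyclohexa-2,5-dien-1-one, via methylene ketone 11 (not isolated)
Conditions: MeCN, 70 °C; then cold 0.5 M HCl wash
Reagents that add atoms: none
Why: Mannich-base route to an α-methylene ketone followed by Michael addition: the acidic triketone protonates the amine, E1cB loss of dimethylamine releases enone 11 at low concentration, the soft ring carbon C-6 of 6 adds to it, and the ketone α-carbon is re-protonated to the more stable trans-2,3-disubstituted cyclopentanone (1S) while the 5R centre is untouched.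

Step 6
Reactants: 12 2-acetyl-3,5-dihydroxy-4,4-bis(3-methylbut-2-en-1-yl)-6-{[(1S,5R)-2-oxo-5-(prop-1-en-2-yl)cyclopentyl]methyl}cyclohexa-2,5-dien-1-one
Product: 13 2-acetyl-3,5-dihydroxy-6-{[(1S,2R,5R)-2-hydroxy-2-methyl-5-(prop-1-en-2-yl)cyclopentyl]methyl}-4,4-bis(3-methylbut-2-en-1-yl)cyclohexa-2,5-dien-1-one
Conditions: CeCl3 (5 equiv), MeMgBr (5 equiv), THF, −78 → 0 °C; then cold 0.5 M HCl
Reagents that add atoms: methylmagnesium bromide, C[Mg]Br
Why: Organocerium (Imamoto) 1,2-addition: the first two equivalents turn the triketone into a dienolate that is inert to the nucleophile, and methyl then adds to the cyclopentanone face anti to the adjacent CH2 arm, so the new OH is cis to that arm (2R).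

Step 7
Reactants: 13 2-acetyl-3,5-dihydroxy-6-{[(1S,2R,5R)-2-hydroxy-2-methyl-5-(prop-1-en-2-yl)cyclopentyl]methyl}-4,4-bis(3-methylbut-2-en-1-yl)cyclohexa-2,5-dien-1-one
Product: 15 (1R,3'R,3a'S,7'R,7a'R)-3-acetyl-7'-hydroperoxy-3',4-dihydroxy-3',7'-dimethyl-5,5-bis(3-methylbut-2-en-1-yl)-1',2',3',3a',4',6',7',7a'-octahydrospiro[cyclohex-3-ene-1,5'-indene]-2,6-dione, via tertiary radical 14 (not isolated)
Conditions: Mn(OAc)3·2H2O (20 mol %), O2 (1 atm), AcOH, 23 °C; preparative HPLC
Reagents that add atoms: dioxygen, O=O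
Why: Proposed new method: trivalent manganese oxidises the triketone enolate to the electrophilic tricarbonylmethyl radical at C-6, which closes 6-endo-trig on the CH2 end of the isopropenyl group through a chair on the trans-disubstituted cyclopentane (5-exo closure would need a trans-bicyclo[3.3.0]octane), the tertiary radical 14 takes up O2 from the equatorial side because the axial side is blocked 1,3-diaxially by the axial spiro carbonyl (7'R, OOH equatorial, methyl axial), and the peroxyl radical is reduced to the hydroperoxide by divalent manganese or by hydrogen transfer from the enol of 13; the spiro centre forms in the same closure, the two chairs differ only in which carbonyl of the planar radical becomes axial, so little bias is expected and the 1R product 15 is separated from its 1S epimer; every atom of 13 and O2 ends up in 15; closest known chemistry is the Snider-type Mn(OAc)3 6-endo oxidative cyclisation and the Nishino-type Mn(OAc)3/O2 hydroperoxidation of alkenes with 1,3-dicarbonyls.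

**Compound list**
1 | methyl acetoacetate (methyl 3-oxobutanoate) | CC(=O)CC(=O)OC | starting material
2 | prenyl bromide (1-bromo-3-methylbut-2-ene) | CC(C)=CCBr | starting material
3 | methyl 2-acetyl-5-methyl-2-(3-methylbut-2-en-1-yl)hex-4-enoate | COC(=O)C(CC=C(C)C)(CC=C(C)C)C(C)=O | intermediate
4 | acetyl chloride | CC(Cl)=O | starting material
5 | methyl 4-acetyl-2,2-bis(3-methylbut-2-en-1-yl)-3,5-dioxohexanoate | COC(=O)C(CC=C(C)C)(CC=C(C)C)C(=O)C(C(C)=O)C(C)=O | intermediate
6 | 2-acetyl-3,5-dihydroxy-4,4-bis(3-methylbut-2-en-1-yl)cyclohexa-2,5-dien-1-one (dienol form of 2-acetyl-4,4-diprenylcyclohexane-1,3,5-trione) | CC(=O)C1=C(O)C(CC=C(C)C)(CC=C(C)C)C(O)=CC1=O | intermediate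
7 | cyclopent-2-en-1-one | O=C1C=CCC1 | starting material
8 | isopropenylmagnesium bromide (prop-1-en-2-ylmagnesium bromide) | CC(=C)[Mg]Br | starting material
9 | bromomagnesium (R)-3-(prop-1-en-2-yl)cyclopent-1-en-1-olate | Br[Mg]OC1=C[C@@H](CC1)C(C)=C | intermediate
10 | (2R,3R)-2-[(dimethylamino)methyl]-3-(prop-1-en-2-yl)cyclopentan-1-one | CN(C)C[C@H]1[C@@H](CCC1=O)C(C)=C | intermediate
11 | (S)-2-methylidene-3-(prop-1-en-2-yl)cyclopentan-1-one | C=C1[C@@H](CCC1=O)C(C)=C | intermediate
12 | 2-acetyl-3,5-dihydroxy-4,4-bis(3-methylbut-2-en-1-yl)-6-{[(1S,5R)-2-oxo-5-(prop-1-en-2-yl)cyclopentyl]methyl}cyclohexa-2,5-dien-1-one | CC(=O)C1=C(O)C(CC=C(C)C)(CC=C(C)C)C(O)=C(C[C@H]2[C@@H](CCC2=O)C(C)=C)C1=O | intermediate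
13 | 2-acetyl-3,5-dihydroxy-6-{[(1S,2R,5R)-2-hydroxy-2-methyl-5-(prop-1-en-2-yl)cyclopentyl]methyl}-4,4-bis(3-methylbut-2-en-1-yl)cyclohexa-2,5-dien-1-one | CC(=O)C1=C(O)C(CC=C(C)C)(CC=C(C)C)C(O)=C(C[C@H]2[C@@H](CC[C@@]2(C)O)C(C)=C)C1=O | intermediate
14 | ring-closed tertiary carbon radical at C-7' (15 without the OOH group; other four stereocentres as in 15) | CC(=O)C1=C(O)C(CC=C(C)C)(CC=C(C)C)C(=O)[C@]2(C[C@H]3[C@@H](CC[C@@]3(C)O)[C](C)C2)C1=O | intermediate
15 | (1R,3'R,3a'S,7'R,7a'R)-3-acetyl-7'-hydroperoxy-3',4-dihydroxy-3',7'-dimethyl-5,5-bis(3-methylbut-2-en-1-yl)-1',2',3',3a',4',6',7',7a'-octahydrospiro[cyclohex-3-ene-1,5'-indene]-2,6-dione (CNP0149131.2) | CC(=O)C1=C(O)C(CC=C(C)C)(CC=C(C)C)C(=O)[C@]2(C[C@H]3[C@@H](CC[C@@]3(C)O)[C@](C)(OO)C2)C1=O | target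

**Step count**
Total: 7 steps. Longest linear sequence: 6 steps (1, 2, 3, 5, 6, 7).

**Three steps most likely to fail**

Step 7 (radical spirocyclisation with O2 capture). Three things can go wrong:
- the C-6 radical can attack a prenyl group on C-4 (5-exo, bicyclo[3.2.1] core) instead of the isopropenyl group;
- O2 can trap the C-6 radical before it cyclises, giving the 6-hydroxy triketone;
- the spiro centre forms with little selectivity.

Fallback, setting out from 13 and returning at 15: N-bromosuccinimide in CH2Cl2 at −78 °C brominates the nucleophilic ring carbon to give the 6-bromo triketone F1. CuBr (10 mol %, monovalent copper) with tris(2-pyridylmethyl)amine in benzene at 60 °C under argon then effects a bromine-atom-transfer 6-endo cyclisation to the tertiary bromide F2; oxygen is absent, so hydroxylation at C-6 cannot compete. AgOSO2CF3 and anhydrous H2O2 in Et2O at −30 °C finally replace bromide by hydroperoxide through the tertiary cation, again from the equatorial side, to give 15.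

Step 4 (asymmetric conjugate addition with Mannich trapping). An alkenyl Grignard reagent on cyclopentenone may give low ee or some 1,2-addition. Fallback, setting out from 7 and returning at 10: ligand-free CuBr·SMe2 (10 mol %) with 8 and the same iminium trapping gives the racemic trans Mannich base F3. Crystallisation from EtOH with O,O'-di-p-toluoyltartaric acid gives the di-p-toluoyltartrate salt F4 of the (2R,3R) amine; the acid is used as whichever enantiomer makes this amine's salt the less soluble one. Aqueous NaHCO3 then frees 10.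

Step 3 (ring closure of the triacylmethane; this also covers over- or under-acylation in step 2). Fallback, setting out from 3 and returning at 6: one acetylation with 4 (1.05 equiv, same MgBr2·OEt2/i-Pr2NEt conditions) gives the β-diketo ester F5. LiN(i-Pr)2 (2.2 equiv) in THF closes the ring through the terminal carbanion of the diketone dianion to the diprenyl trione F6. Ac2O/Et3N gives the enol acetate F7, and 4-(dimethylamino)pyridine moves the acetyl group from oxygen to carbon to give 6.

**Further compounds**
F1 | step 7 | 2-acetyl-6-bromo-3-hydroxy-6-{[(1S,2R,5R)-2-hydroxy-2-methyl-5-(prop-1-en-2-yl)cyclopentyl]methyl}-4,4-bis(3-methylbut-2-en-1-yl)cyclohex-2-ene-1,5-dione (both C-6 epimers) | CC(=O)C1=C(O)C(CC=C(C)C)(CC=C(C)C)C(=O)C(Br)(C[C@H]2[C@@H](CC[C@@]2(C)O)C(C)=C)C1=O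
F2 | step 7 | 7'-bromo analogue of 15 (Br in place of OOH, either C-7' configuration) | CC(=O)C1=C(O)C(CC=C(C)C)(CC=C(C)C)C(=O)[C@]2(C[C@H]3[C@@H](CC[C@@]3(C)O)C(C)(Br)C2)C1=O
F3 | step 4 | racemic trans-2-[(dimethylamino)methyl]-3-(prop-1-en-2-yl)cyclopentan-1-one | CN(C)CC1C(CCC1=O)C(C)=C
F4 | step 4 | (2R,3R)-2-[(dimethylamino)methyl]-3-(prop-1-en-2-yl)cyclopentan-1-one 2,3-bis(4-methylbenzoyloxy)butanedioic acid salt (one enantiomer of the acid, its stereocentres left unspecified in the SMILES) | CN(C)C[C@H]1[C@@H](CCC1=O)C(C)=C.OC(=O)C(OC(=O)c1ccc(C)cc1)C(OC(=O)c1ccc(C)cc1)C(O)=O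
F5 | step 3 | methyl 2,2-bis(3-methylbut-2-en-1-yl)-3,5-dioxohexanoate | COC(=O)C(CC=C(C)C)(CC=C(C)C)C(=O)CC(C)=O
F6 | step 3 | 3,5-dihydroxy-4,4-bis(3-methylbut-2-en-1-yl)cyclohexa-2,5-dien-1-one | O=C1C=C(O)C(CC=C(C)C)(CC=C(C)C)C(O)=C1
F7 | step 3 | 5-hydroxy-6,6-bis(3-methylbut-2-en-1-yl)-3-oxocyclohexa-1,4-dien-1-yl acetate | CC(=O)OC1=CC(=O)C=C(O)C1(CC=C(C)C)CC=C(C)C
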